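Numbering used throughout: 1 2,6‑dibromoanisole; 2 arylboronate; 3 phenol; 4 TIPS ether; 5 4‑methylpent‑3‑enoic acid; 6 Weinreb amide; 7 aryllithium; 8 ketone; 9 (R)‑alcohol; 10 key‑step precursor; 11 furan; 12 2‑bromoaryllithium; 13 aryne; 14 cycloadduct; 15 and 16 naphthols; 17 protected quinone; 18 hydroxyquinone carbinol; 19 3‑methylbut‑2‑enoic acid; 20 target.

## Analysis of the target

Target 20 is a 1,4‑naphthoquinone. Ring B (C1 to C4, with C1=O, C2=C3 and C4=O) carries no substituent, whereas ring A (C4a, C5 to C8, C8a) carries a methyl ether at C5, the side chain at C6, hydrogen at C7 and a free phenol at C8 that is hydrogen‑bonded to the C1 carbonyl. The side chain holds the only stereocentre, C1′, which is benzylic, R‑configured and acylated by 3‑methylbut‑2‑enoic acid; only absolute control is needed, and it must not be lost by ionisation of the benzylic C–O bond. The quinone does not tolerate bases, hydrides or nucleophiles, the trisubstituted C3′=C4′ alkene is open to hydroboration and electrophiles, the free C1′ carbinol can close onto that alkene under acid, and the enoate can deconjugate or accept nucleophiles. The difficulty lies less in the carbon skeleton than in the four ring oxygens at C1, C4, C5 and C8, which sit in three different states (two carbonyls, one methyl ether, one phenol). A route through a symmetrically oxygenated naphthalene must later tell ring A from ring B, and oxidants tend to place the quinone in the more electron‑rich, alkylated ring A. The strategy rests on ring B being unsubstituted and symmetric about C2=C3, so that its four carbons, and for a time one bridging oxygen, can come from furan and be joined to the C4a–C8a edge of a benzene that already carries the C5 methyl ether, the masked C8 oxygen and the complete side chain. C4a–C8a thereby becomes an aryne bond, and ring B is left with a single hydroxyl after bridge opening, which decides where the quinone forms.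

## Retrosynthetic reasoning

The first cut is the ester C–O bond of 20, giving hydroxyquinone 18 and 3‑methylbut‑2‑enoic acid 19. The enoate has acidic γ‑hydrogens and an electrophilic β‑carbon and would not survive a lithium amide, so it goes on last. The forward acylation must choose the secondary carbinol over the C8 phenol, which the hydrogen bond of that phenol to C1=O should ensure.

Compound 18 is traced to its bis‑silyl ether 17. The C8 and C1′ hydroxyls must be masked through the organolithium, amide‑base and oxidation steps. Silyl ethers are chosen because fluoride removes both at once without acid strong enough to close the carbinol onto the prenyl alkene.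

The two carbonyl groups of 17 are taken back to a single naphthol hydroxyl, at C1 in 15 or at C4 in 16. Ring A has no free hydroxyl at this stage, so oxidation of the lone naphthol can only place the quinone in ring B. Both naphthols are isomers of the oxygen‑bridged compound 14 by cleavage of one bridge C–O bond, and whichever bond breaks, the same quinone results.

The central disconnection cuts C1–C8a and C4–C4a of 14, giving aryne 13 and furan 11. It is made here because ring B has no substituents, so a symmetric four‑carbon partner brings no regiochemical question. It also confines all differentiation of the ring oxygens to a benzene precursor. Aryne 13 comes from bromoarene 10 by loss of H–C8a and Br–C4a. The forward step must metalate the one ring position next to bromine and trap the aryne faster than the amide base adds to it.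

Precursor 10 is the silyl ether of carbinol 9, and 9 is cut at its C1′–H bond to aryl ketone 8. An aryl alkyl ketone is a reliable substrate for oxazaborolidine‑catalysed reduction, so the stereocentre is set by the catalyst alone.

Ketone 8 is cut at the C6–C1′ bond into dibromide 4 and Weinreb amide 6, the latter made from 4‑methylpent‑3‑enoic acid 5. Dibromide 4 is symmetric, so exchange of either bromine gives the same aryllithium 7. One bromine thus serves to attach the side chain and the other remains as the leaving group of the aryne.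

Dibromide 4 is the silyl ether of phenol 3, whose C–O bond is cut back through boronate 2 to 2,6‑dibromoanisole 1. In 1 only the hydrogen para to the methoxy group has no ortho neighbour, so a sterically governed C–H borylation should place the future C8 oxygen without any directing group.

## Alternatives that were turned down

Alternative 1: Moore ring expansion. The disconnection cuts C8–C8a and folds C5 to C8 into a four‑membered ring. The precursor is cyclobutenone A2, a 4‑(2,5‑dimethoxyphenyl)‑4‑methoxycyclobut‑2‑en‑1‑one with the carbamate‑protected (R) side chain at C3. On heating in toluene A2 should open to an aryl vinylketene, which closes onto the free ortho carbon of the aryl group and tautomerises to naphthol A1.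
- For: the step needs no reagent, runs under neutral conditions and fixes the substitution of ring A through the cyclobutenone. On mildness it is stronger than the aryne step, which needs a strong base and a hindered deprotonation.
- Against: in A1 ring B is a 1,4‑dimethoxybenzene and ring A a para‑methoxynaphthol. Oxidative demethylation would attack the more electron‑rich ring A and give the wrong quinone with loss of the C5 methyl ether, unless C8–OH is first masked as an ester and unmasked afterwards.
- Against: the diisopropylcarbamate needs a hydride or a strong nucleophile for removal, so it must go before any quinone exists. A2 itself, with a quaternary aryl(methoxy) carbon and the chiral side chain, would take at least as long to make as the seven steps to 10.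
- Comparison: four to five steps would follow A1, against four after 14. The chosen route gives up the mild key step but never asks an oxidant to tell ring A from ring B.

Alternative 2: Tamura annulation. The disconnection cuts C4a–C5 and C8–C8a, so that ring A comes from hydroxypyrone A4 (the enol form of a methoxyglutaconic anhydride carrying the silylated side chain) and 1,4‑benzoquinone A5. The sodium salt of A4 should add across one C=C of A5 in a [4+2] sense; decarboxylation, aromatisation and oxidation by excess A5 would give quinone A3.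
- For: this is the most convergent plan. A3 has the quinone, the C5 methyl ether and the free C8 phenol in place, so only desilylation and esterification remain, two steps against four in the chosen route. On step economy after the key step it is stronger.
- Against: in the anion of A4 the C1′–O bond is β to carbanionic ring carbons, so loss of silanolate is likely, and C1′–H is vinylogously acidic, which puts the stereocentre at risk.
- Against: simple glutaconic anhydrides are less dependable annulation partners than homophthalic ones, A5 is prone to conjugate addition and electron transfer with enolates, and A4 has no short access.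
- Comparison: the chosen route keeps C1′ as a non‑acidic benzylic silyl ether during its base step and starts from a commercial arene, at the price of two more steps at the end.

Alternative 3: Dötz benzannulation. The disconnection cuts C7–C8, C5–C6 and C4a–C5; ring A comes from chromium carbene complex A7, the (R)‑propargylic silyl ether A8 and one carbonyl ligand. Warming A7 with A8 in THF and oxidative decomplexation in air should give naphthol A6.
- For: three C–C bonds form in one step with predictable regiochemistry, and the stereocentre arrives in a small alkyne that is easy to make enantiopure. On bond count per step it is stronger than the aryne cycloaddition.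
- Against: in A6 the new free hydroxyl sits at C5, where the target has the methyl ether, and C8 carries the 2‑(trimethylsilyl)ethyl ether, where the target has the phenol. The hindered C5–OH must be methylated and C8–O unmasked.
- Against: the dimethoxy ring B must then be oxidised selectively while the more electron‑rich, alkylated ring A is spared, the same selectivity problem as in alternative 1. Stoichiometric chromium is also needed.
- Comparison: five or more steps would follow A6. The chosen route sets the oxidation level of ring B through a single naphthol hydroxyl and needs no ring‑selective oxidant.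

Key step: step 8

Remark on the chemistry: the locants of the target quinone (C1 and C4 carbonyl carbons, C5 OMe, C6 side chain, C8 OH, C1′ the carbinol carbon) are used for all bicyclic intermediates; 14, 15 and 16 are carried as mixtures because their extra isomerism disappears at 17.

## Route

Step 1
Reactants: 1 2,6‑dibromoanisole
Product: 2 2‑(3,5‑dibromo‑4‑methoxyphenyl)‑4,4,5,5‑tetramethyl‑1,3,2‑dioxaborolane
Conditions: [Ir(OMe)(cod)]2 (cat.), 4,4′‑di‑tert‑butyl‑2,2′‑bipyridine (cat.), B2pin2, THF, 80 °C
Reagents that add atoms: bis(pinacolato)diboron, CC1(C)OB(OC1(C)C)B1OC(C)(C)C(C)(C)O1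
Why: Iridium‑catalysed aromatic C–H borylation is governed by sterics; in 1 only the hydrogen para to OMe has no ortho substituent, so the boryl group should enter there, and C–Br bonds are tolerated.

Step 2
Reactants: 2 2‑(3,5‑dibromo‑4‑methoxyphenyl)‑4,4,5,5‑tetramethyl‑1,3,2‑dioxaborolane
Product: 3 3,5‑dibromo‑4‑methoxyphenol
Conditions: H2O2 (30 % aq.), NaOH, THF, 0 °C → rt
Reagents that add atoms: hydrogen peroxide, OO
Why: Oxidation of an arylboronate by alkaline peroxide (1,2‑shift of the aryl group from boron to oxygen) should give the phenol at the borylated carbon; the aryl bromides and the methyl ether are inert.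

Step 3
Reactants: 3 3,5‑dibromo‑4‑methoxyphenol
Product: 4 (3,5‑dibromo‑4‑methoxyphenoxy)triisopropylsilane
Conditions: iPr3SiCl, imidazole, DMF, rt
Reagents that add atoms: triisopropylsilyl chloride, CC(C)[Si](Cl)(C(C)C)C(C)C
Why: Imidazole‑promoted silylation of a phenol; the triisopropylsilyl ether is chosen because it should survive n‑BuLi, LiN(iPr)2 and catalytic acid and resist silyl migration.

Step 4
Reactants: 5 4‑methylpent‑3‑enoic acid
Product: 6 N‑methoxy‑N‑methyl‑4‑methylpent‑3‑enamide
Conditions: 1,1′‑carbonyldiimidazole, CH2Cl2, rt; then MeNH(OMe)·HCl, rt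
Reagents that add atoms: N,O‑dimethylhydroxylamine hydrochloride, CNOC.Cl
Why: Weinreb amide formation through the acyl imidazolide; the near‑neutral conditions should keep the β,γ‑alkene out of conjugation.

Step 5
Reactants: 4 (3,5‑dibromo‑4‑methoxyphenoxy)triisopropylsilane; 6 N‑methoxy‑N‑methyl‑4‑methylpent‑3‑enamide
Product: 8 1‑[3‑bromo‑2‑methoxy‑5‑(triisopropylsilyloxy)phenyl]‑4‑methylpent‑3‑en‑1‑one, via aryllithium 7 (not isolated)
Conditions: n‑BuLi (1.0 equiv), THF, −78 °C; then 6, −78 → 0 °C; aq. NH4Cl
Reagents that add atoms: n‑butyllithium, [Li]CCCC (lithium of intermediate 7)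
Why: Bromine–lithium exchange on the symmetric dibromide gives the same aryllithium 7 whichever bromine reacts, and the Weinreb ketone synthesis stops at the chelated tetrahedral adduct, so the β,γ‑unsaturated ketone should be released only on quenching and no second addition occurs.

Step 6
Reactants: 8 1‑[3‑bromo‑2‑methoxy‑5‑(triisopropylsilyloxy)phenyl]‑4‑methylpent‑3‑en‑1‑one
Product: 9 (1R)‑1‑[3‑bromo‑2‑methoxy‑5‑(triisopropylsilyloxy)phenyl]‑4‑methylpent‑3‑en‑1‑ol
Conditions: (S)‑2‑methyl‑CBS‑oxazaborolidine (20 mol %), catecholborane, toluene, −78 °C; then MeOH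
Reagents that add atoms: none
Why: Corey–Bakshi–Shibata reduction: the ketone binds the catalyst boron with the large aryl group away from the catalyst substituent, and hydride is delivered to the face that gives the (R)‑carbinol, the sense known for aryl alkyl ketones with the (S)‑catalyst; catecholborane is used because it should not hydroborate the trisubstituted alkene at −78 °C.

Step 7
Reactants: 9 (1R)‑1‑[3‑bromo‑2‑methoxy‑5‑(triisopropylsilyloxy)phenyl]‑4‑methylpent‑3‑en‑1‑ol
Product: 10 {3‑bromo‑5‑[(1R)‑1‑(tert‑butyldimethylsilyloxy)‑4‑methylpent‑3‑enyl]‑4‑methoxyphenoxy}triisopropylsilane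
Conditions: tBuMe2SiCl, imidazole, DMF, rt → 40 °C
Reagents that add atoms: tert‑butyldimethylsilyl chloride, CC(C)(C)[Si](C)(C)Cl
Why: Silylation of a secondary benzylic alcohol forms only an O–Si bond, so C1′ keeps its configuration, and the silyl ether removes the one acidic hydrogen before the amide base step.

Step 8
Reactants: 10 {3‑bromo‑5‑[(1R)‑1‑(tert‑butyldimethylsilyloxy)‑4‑methylpent‑3‑enyl]‑4‑methoxyphenoxy}triisopropylsilane; 11 furan
Product: 14 5‑methoxy‑6‑[(1R)‑1‑(tert‑butyldimethylsilyloxy)‑4‑methylpent‑3‑enyl]‑8‑(triisopropylsilyloxy)‑1,4‑dihydro‑1,4‑epoxynaphthalene (both bridgehead diastereomers), via 2‑bromoaryllithium 12 (not isolated), via aryne 13 (not isolated)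
Conditions: LiN(iPr)2 (2 equiv), furan (20 equiv), THF, −78 → 0 °C
Reagents that add atoms: lithium diisopropylamide, [Li]N(C(C)C)C(C)C (lithium of intermediate 12)
Why: LiN(iPr)2 should remove H–C8a, the only ring hydrogen next to bromine and the one acidified by both the C4a–Br and the C8–O bonds, and the 2‑bromoaryllithium 12 then loses LiBr to give aryne 13 with the strained bond between C4a and C8a. Furan 11, present in large excess, adds as the 4π partner in a concerted suprafacial [4+2] cycloaddition that forms C1–C8a and C4–C4a together and closes ring B as a six‑membered carbocycle bridged by the furan oxygen. The closest known reaction type is the lithium amide dehydrobromination of 2‑bromo‑1,4‑dialkoxybenzenes in furan, an aryne Diels–Alder reaction that gives 5,8‑dialkoxy‑1,4‑dihydro‑1,4‑epoxynaphthalenes. The ring closes by intermolecular cycloaddition, so both bonds form on one face of the furan and the cis bridge follows from geometry. The new bridgehead centres C1 and C4 are fixed relative to each other but not relative to C1′, so two diastereomers are expected; no control is needed because both centres become sp2 in step 9, and C1′ is untouched since its hydrogen is not acidic. The step needs site selectivity in the metalation, which the substrate secures because C7–H has no neighbouring leaving group and lies between the silyloxy group and the branched side chain, so lithiation there is unproductive and reversible. No regiocontrol is needed in the cycloaddition because 11 is symmetric, and the side chain at C6 cannot reach the aryne. The bulky silyl group on the C8 oxygen slows the metalation, which is why warming to 0 °C and a hindered, poorly nucleophilic amide in excess furan are specified.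

Step 9
Reactants: 14 5‑methoxy‑6‑[(1R)‑1‑(tert‑butyldimethylsilyloxy)‑4‑methylpent‑3‑enyl]‑8‑(triisopropylsilyloxy)‑1,4‑dihydro‑1,4‑epoxynaphthalene
Product: 15 5‑methoxy‑6‑[(1R)‑1‑(tert‑butyldimethylsilyloxy)‑4‑methylpent‑3‑enyl]‑8‑(triisopropylsilyloxy)naphthalen‑1‑ol and 16 8‑methoxy‑7‑[(1R)‑1‑(tert‑butyldimethylsilyloxy)‑4‑methylpent‑3‑enyl]‑5‑(triisopropylsilyloxy)naphthalen‑1‑ol (regioisomers, carried on together without purification)
Conditions: camphorsulfonic acid (10 mol %), CH2Cl2, 0 °C
Reagents that add atoms: none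
Why: Acid‑catalysed isomerisation of a 1,4‑dihydro‑1,4‑epoxynaphthalene to a 1‑naphthol: protonation of the bridge oxygen, ionisation at a bridgehead that is stabilised by the ortho oxygen donor on C5 or C8, and loss of a proton to aromatise; either ionisation gives a naphthol that leads to the same quinone, and a catalytic anhydrous sulfonic acid in an aprotic solvent should spare both silyl ethers.

Step 10
Reactants: 15 5‑methoxy‑6‑[(1R)‑1‑(tert‑butyldimethylsilyloxy)‑4‑methylpent‑3‑enyl]‑8‑(triisopropylsilyloxy)naphthalen‑1‑ol; 16 8‑methoxy‑7‑[(1R)‑1‑(tert‑butyldimethylsilyloxy)‑4‑methylpent‑3‑enyl]‑5‑(triisopropylsilyloxy)naphthalen‑1‑ol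
Product: 17 5‑methoxy‑6‑[(1R)‑1‑(tert‑butyldimethylsilyloxy)‑4‑methylpent‑3‑enyl]‑8‑(triisopropylsilyloxy)naphthalene‑1,4‑dione
Conditions: (KSO3)2NO (2.5 equiv), KH2PO4, acetone/H2O, 0 °C → rt
Reagents that add atoms: potassium nitrosodisulfonate (KSO3)2NO, [K+].[K+].[O-]S(=O)(=O)N([O])S(=O)(=O)[O-]
Why: Teuber oxidation: one nitrosodisulfonate radical abstracts the naphthol hydrogen and a second adds at the free para position (C4 in 15, C1 in 16), and collapse gives the para‑quinone; ring A has no free hydroxyl, so only ring B should be oxidised and both naphthols converge.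

Step 11
Reactants: 17 5‑methoxy‑6‑[(1R)‑1‑(tert‑butyldimethylsilyloxy)‑4‑methylpent‑3‑enyl]‑8‑(triisopropylsilyloxy)naphthalene‑1,4‑dione
Product: 18 8‑hydroxy‑6‑[(1R)‑1‑hydroxy‑4‑methylpent‑3‑enyl]‑5‑methoxynaphthalene‑1,4‑dione
Conditions: HF·pyridine, pyridine, THF, 0 °C → rt
Reagents that add atoms: none
Why: Fluoride cleavage of both Si–O bonds under buffered, non‑basic conditions that a quinone should tolerate; only Si–O bonds break, so C1′ is not touched, and the acidity is too low to close the carbinol onto the alkene.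

Step 12
Reactants: 18 8‑hydroxy‑6‑[(1R)‑1‑hydroxy‑4‑methylpent‑3‑enyl]‑5‑methoxynaphthalene‑1,4‑dione; 19 3‑methylbut‑2‑enoic acid
Product: 20 (1R)‑1‑(4‑hydroxy‑1‑methoxy‑5,8‑dioxo‑5,8‑dihydronaphthalen‑2‑yl)‑4‑methylpent‑3‑enyl 3‑methylbut‑2‑enoate (target)
Conditions: N,N′‑dicyclohexylcarbodiimide, 4‑(dimethylamino)pyridine (cat.), CH2Cl2, 0 °C → rt
Reagents that add atoms: none
Why: Steglich esterification: the C8 phenol is tied up in a hydrogen bond to C1=O and is a poor nucleophile, so the acyl pyridinium should be taken up by the secondary carbinol, with retention because the C1′–O bond is not broken.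

## Compound list

1 | 2,6‑dibromoanisole | COc1c(Br)cccc1Br | starting material
2 | 2‑(3,5‑dibromo‑4‑methoxyphenyl)‑4,4,5,5‑tetramethyl‑1,3,2‑dioxaborolane | COc1c(Br)cc(cc1Br)B1OC(C)(C)C(C)(C)O1 | intermediate
3 | 3,5‑dibromo‑4‑methoxyphenol | COc1c(Br)cc(O)cc1Br | intermediate
4 | (3,5‑dibromo‑4‑methoxyphenoxy)triisopropylsilane | COc1c(Br)cc(O[Si](C(C)C)(C(C)C)C(C)C)cc1Br | intermediate
5 | 4‑methylpent‑3‑enoic acid | CC(C)=CCC(=O)O | starting material
6 | N‑methoxy‑N‑methyl‑4‑methylpent‑3‑enamide | CC(C)=CCC(=O)N(C)OC | intermediate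
7 | [3‑bromo‑2‑methoxy‑5‑(triisopropylsilyloxy)phenyl]lithium | COc1c(Br)cc(O[Si](C(C)C)(C(C)C)C(C)C)cc1[Li] | intermediate (not isolated)
8 | 1‑[3‑bromo‑2‑methoxy‑5‑(triisopropylsilyloxy)phenyl]‑4‑methylpent‑3‑en‑1‑one | COc1c(Br)cc(O[Si](C(C)C)(C(C)C)C(C)C)cc1C(=O)CC=C(C)C | intermediate
9 | (1R)‑1‑[3‑bromo‑2‑methoxy‑5‑(triisopropylsilyloxy)phenyl]‑4‑methylpent‑3‑en‑1‑ol | COc1c(Br)cc(O[Si](C(C)C)(C(C)C)C(C)C)cc1[C@@H](CC=C(C)C)O | intermediate
10 | {3‑bromo‑5‑[(1R)‑1‑(tert‑butyldimethylsilyloxy)‑4‑methylpent‑3‑enyl]‑4‑methoxyphenoxy}triisopropylsilane | COc1c(Br)cc(O[Si](C(C)C)(C(C)C)C(C)C)cc1[C@@H](CC=C(C)C)O[Si](C)(C)C(C)(C)C | intermediate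
11 | furan | c1ccoc1 | starting material
12 | {2‑bromo‑4‑[(1R)‑1‑(tert‑butyldimethylsilyloxy)‑4‑methylpent‑3‑enyl]‑3‑methoxy‑6‑(triisopropylsilyloxy)phenyl}lithium | COc1c(Br)c([Li])c(O[Si](C(C)C)(C(C)C)C(C)C)cc1[C@@H](CC=C(C)C)O[Si](C)(C)C(C)(C)C | intermediate (not isolated)
13 | 3‑methoxy‑4‑[(1R)‑1‑(tert‑butyldimethylsilyloxy)‑4‑methylpent‑3‑enyl]‑6‑(triisopropylsilyloxy)‑1,2‑didehydrobenzene (aryne) | COC1=C([C@@H](CC=C(C)C)O[Si](C)(C)C(C)(C)C)C=C(O[Si](C(C)C)(C(C)C)C(C)C)C#C1 | intermediate (not isolated)
14 | 5‑methoxy‑6‑[(1R)‑1‑(tert‑butyldimethylsilyloxy)‑4‑methylpent‑3‑enyl]‑8‑(triisopropylsilyloxy)‑1,4‑dihydro‑1,4‑epoxynaphthalene (both bridgehead diastereomers) | COc1c([C@@H](CC=C(C)C)O[Si](C)(C)C(C)(C)C)cc(O[Si](C(C)C)(C(C)C)C(C)C)c2c1C1C=CC2O1 | intermediate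
15 | 5‑methoxy‑6‑[(1R)‑1‑(tert‑butyldimethylsilyloxy)‑4‑methylpent‑3‑enyl]‑8‑(triisopropylsilyloxy)naphthalen‑1‑ol | COc1c([C@@H](CC=C(C)C)O[Si](C)(C)C(C)(C)C)cc(O[Si](C(C)C)(C(C)C)C(C)C)c2c(O)cccc12 | intermediate
16 | 8‑methoxy‑7‑[(1R)‑1‑(tert‑butyldimethylsilyloxy)‑4‑methylpent‑3‑enyl]‑5‑(triisopropylsilyloxy)naphthalen‑1‑ol | COc1c([C@@H](CC=C(C)C)O[Si](C)(C)C(C)(C)C)cc(O[Si](C(C)C)(C(C)C)C(C)C)c2cccc(O)c12 | intermediate
17 | 5‑methoxy‑6‑[(1R)‑1‑(tert‑butyldimethylsilyloxy)‑4‑methylpent‑3‑enyl]‑8‑(triisopropylsilyloxy)naphthalene‑1,4‑dione | COc1c([C@@H](CC=C(C)C)O[Si](C)(C)C(C)(C)C)cc(O[Si](C(C)C)(C(C)C)C(C)C)c2c1C(=O)C=CC2=O | intermediate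
18 | 8‑hydroxy‑6‑[(1R)‑1‑hydroxy‑4‑methylpent‑3‑enyl]‑5‑methoxynaphthalene‑1,4‑dione | COc1c([C@@H](CC=C(C)C)O)cc(O)c2c1C(=O)C=CC2=O | intermediate
19 | 3‑methylbut‑2‑enoic acid | CC(C)=CC(=O)O | starting material
20 | (1R)‑1‑(4‑hydroxy‑1‑methoxy‑5,8‑dioxo‑5,8‑dihydronaphthalen‑2‑yl)‑4‑methylpent‑3‑enyl 3‑methylbut‑2‑enoate | COc1c([C@@H](CC=C(C)C)OC(=O)C=C(C)C)cc(O)c2c1C(=O)C=CC2=O | target

## Step count and least certain steps

Total step count: 12. Longest linear sequence: 11 steps (steps 1, 2, 3, 5, 6, 7, 8, 9, 10, 11, 12); step 4 is a one‑step branch that joins at step 5.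

Step 8 (key step). The most likely failure is slow or incomplete metalation at C8a, because the triisopropylsilyl group shields that hydrogen and a silyloxy group assists lithiation poorly; on forcing, the aryne may be captured by the amide or by lithiated furan instead of undergoing cycloaddition. The fallback replaces the shielding silyl ether by a small, lithium‑coordinating acetal. It sets out from 10 and returns at 18.
- Bu4NF (1 equiv, THF, 0 °C) should cleave the aryl silyl ether much faster than the secondary alkyl one and give 3‑bromo‑5‑[(1R)‑1‑(tert‑butyldimethylsilyloxy)‑4‑methylpent‑3‑enyl]‑4‑methoxyphenol F1.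
- Chloromethyl methyl ether and iPr2NEt in CH2Cl2 convert it into the methoxymethyl ether F2.
- LiN(iPr)2 and furan 11 at −78 °C should now metalate quickly between bromine and the acetal oxygen and give the methoxymethyl‑protected epoxynaphthalene F3.
- Camphorsulfonic acid (cat.) in CH2Cl2 opens the bridge to the C1 naphthol F4 and the C4 naphthol F5, and (KSO3)2NO oxidises both to the methoxymethyl‑protected quinone F6.
- CF3CO2H in CH2Cl2 at 0 °C removes the acetal, which is peri to C1=O and the most labile group, to give the 8‑hydroxyquinone silyl ether F7; HF·pyridine then gives 18.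

Step 9. The most likely failure is ionisation of the benzylic silyl ether next to the C5 methoxy group, followed by attack of the prenyl alkene on the cation or loss of the silyl group, in competition with bridge opening. The fallback avoids the acid step by changing the diene. It sets out from 10 and returns at 17.
- Compound 10 is treated with LiN(iPr)2 in the presence of 2‑methoxyfuran. The cycloadduct is a bridgehead ketal that should open on work‑up, without added acid, to 4,5‑dimethoxy‑6‑[(1R)‑1‑(tert‑butyldimethylsilyloxy)‑4‑methylpent‑3‑enyl]‑8‑(triisopropylsilyloxy)naphthalen‑1‑ol F8 and its regioisomer 4,8‑dimethoxy‑7‑[(1R)‑1‑(tert‑butyldimethylsilyloxy)‑4‑methylpent‑3‑enyl]‑5‑(triisopropylsilyloxy)naphthalen‑1‑ol F9.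
- PhI(OAc)2 in aqueous MeCN at 0 °C oxidises either para‑methoxynaphthol, with loss of methanol, to 17.

Step 6. The most likely failure is erosion of enantioselectivity through uncatalysed reduction by catecholborane or through poor size discrimination between the ortho‑methoxyaryl group and the unsaturated chain. The fallback sets C1′ by C–C bond formation instead of reduction. It sets out from 4 and returns at 9.
- Dibromide 4 is lithiated as in step 5 and quenched with DMF to give 3‑bromo‑2‑methoxy‑5‑(triisopropylsilyloxy)benzaldehyde F10.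
- Brown allylation with the B‑allyldiisopinocampheylborane derived from (−)‑α‑pinene (Et2O, −78 °C, oxidative work‑up) should give, by the facial sense established for aryl aldehydes, (1R)‑1‑[3‑bromo‑2‑methoxy‑5‑(triisopropylsilyloxy)phenyl]but‑3‑en‑1‑ol F11.
- Cross‑metathesis with 2‑methylbut‑2‑ene (second‑generation Grubbs catalyst, RuCl2(=CHPh)(H2IMes)(PCy3), 40 °C) turns the terminal alkene into the prenyl terminus and gives 9.

Step 12. The most likely failure is competing acylation of the C8 phenol, or migration of the enoate double bond out of conjugation through a ketene formed from the activated acid. The fallback esterifies while the phenol is still silylated. It sets out from 17 and returns at 20.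
- Camphorsulfonic acid in MeOH/CH2Cl2 at 0 °C should cleave the alkyl silyl ether and leave the aryl silyl ether, giving 6‑[(1R)‑1‑hydroxy‑4‑methylpent‑3‑enyl]‑5‑methoxy‑8‑(triisopropylsilyloxy)naphthalene‑1,4‑dione F12.
- Steglich esterification with 19 gives the silyl‑protected ester (1R)‑1‑[1‑methoxy‑5,8‑dioxo‑4‑(triisopropylsilyloxy)‑5,8‑dihydronaphthalen‑2‑yl]‑4‑methylpent‑3‑enyl 3‑methylbut‑2‑enoate F13.
- HF·pyridine then frees the phenol and gives 20.

## Further compounds

F1 | step 8 | 3‑bromo‑5‑[(1R)‑1‑(tert‑butyldimethylsilyloxy)‑4‑methylpent‑3‑enyl]‑4‑methoxyphenol | COc1c(Br)cc(O)cc1[C@@H](CC=C(C)C)O[Si](C)(C)C(C)(C)C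
F2 | step 8 | 1‑bromo‑3‑[(1R)‑1‑(tert‑butyldimethylsilyloxy)‑4‑methylpent‑3‑enyl]‑2‑methoxy‑5‑(methoxymethoxy)benzene | COc1c(Br)cc(OCOC)cc1[C@@H](CC=C(C)C)O[Si](C)(C)C(C)(C)C
F3 | step 8 | 5‑methoxy‑8‑(methoxymethoxy)‑6‑[(1R)‑1‑(tert‑butyldimethylsilyloxy)‑4‑methylpent‑3‑enyl]‑1,4‑dihydro‑1,4‑epoxynaphthalene (both bridgehead diastereomers) | COc1c([C@@H](CC=C(C)C)O[Si](C)(C)C(C)(C)C)cc(OCOC)c2c1C1C=CC2O1
F4 | step 8 | 5‑methoxy‑8‑(methoxymethoxy)‑6‑[(1R)‑1‑(tert‑butyldimethylsilyloxy)‑4‑methylpent‑3‑enyl]naphthalen‑1‑ol | COc1c([C@@H](CC=C(C)C)O[Si](C)(C)C(C)(C)C)cc(OCOC)c2c(O)cccc12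
F5 | step 8 | 8‑methoxy‑5‑(methoxymethoxy)‑7‑[(1R)‑1‑(tert‑butyldimethylsilyloxy)‑4‑methylpent‑3‑enyl]naphthalen‑1‑ol | COc1c([C@@H](CC=C(C)C)O[Si](C)(C)C(C)(C)C)cc(OCOC)c2cccc(O)c12
F6 | step 8 | 5‑methoxy‑8‑(methoxymethoxy)‑6‑[(1R)‑1‑(tert‑butyldimethylsilyloxy)‑4‑methylpent‑3‑enyl]naphthalene‑1,4‑dione | COc1c([C@@H](CC=C(C)C)O[Si](C)(C)C(C)(C)C)cc(OCOC)c2c1C(=O)C=CC2=O
F7 | step 8 | 8‑hydroxy‑5‑methoxy‑6‑[(1R)‑1‑(tert‑butyldimethylsilyloxy)‑4‑methylpent‑3‑enyl]naphthalene‑1,4‑dione | COc1c([C@@H](CC=C(C)C)O[Si](C)(C)C(C)(C)C)cc(O)c2c1C(=O)C=CC2=O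
F8 | step 9 | 4,5‑dimethoxy‑6‑[(1R)‑1‑(tert‑butyldimethylsilyloxy)‑4‑methylpent‑3‑enyl]‑8‑(triisopropylsilyloxy)naphthalen‑1‑ol | COc1c([C@@H](CC=C(C)C)O[Si](C)(C)C(C)(C)C)cc(O[Si](C(C)C)(C(C)C)C(C)C)c2c(O)ccc(OC)c12
F9 | step 9 | 4,8‑dimethoxy‑7‑[(1R)‑1‑(tert‑butyldimethylsilyloxy)‑4‑methylpent‑3‑enyl]‑5‑(triisopropylsilyloxy)naphthalen‑1‑ol | COc1c([C@@H](CC=C(C)C)O[Si](C)(C)C(C)(C)C)cc(O[Si](C(C)C)(C(C)C)C(C)C)c2c(OC)ccc(O)c12
F10 | step 6 | 3‑bromo‑2‑methoxy‑5‑(triisopropylsilyloxy)benzaldehyde | COc1c(Br)cc(O[Si](C(C)C)(C(C)C)C(C)C)cc1C=O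
F11 | step 6 | (1R)‑1‑[3‑bromo‑2‑methoxy‑5‑(triisopropylsilyloxy)phenyl]but‑3‑en‑1‑ol | COc1c(Br)cc(O[Si](C(C)C)(C(C)C)C(C)C)cc1[C@@H](CC=C)O
F12 | step 12 | 6‑[(1R)‑1‑hydroxy‑4‑methylpent‑3‑enyl]‑5‑methoxy‑8‑(triisopropylsilyloxy)naphthalene‑1,4‑dione | COc1c([C@@H](CC=C(C)C)O)cc(O[Si](C(C)C)(C(C)C)C(C)C)c2c1C(=O)C=CC2=O
F13 | step 12 | (1R)‑1‑[1‑methoxy‑5,8‑dioxo‑4‑(triisopropylsilyloxy)‑5,8‑dihydronaphthalen‑2‑yl]‑4‑methylpent‑3‑enyl 3‑methylbut‑2‑enoate | COc1c([C@@H](CC=C(C)C)OC(=O)C=C(C)C)cc(O[Si](C(C)C)(C(C)C)C(C)C)c2c1C(=O)C=CC2=O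
A1 | alternative 1 | (1R)‑1‑(4‑hydroxy‑1,5,8‑trimethoxynaphthalen‑2‑yl)‑4‑methylpent‑3‑enyl N,N‑diisopropylcarbamate | COc1c([C@@H](CC=C(C)C)OC(=O)N(C(C)C)C(C)C)cc(O)c2c(OC)ccc(OC)c12
A2 | alternative 1 | (1R)‑1‑[4‑(2,5‑dimethoxyphenyl)‑4‑methoxy‑1‑oxocyclobut‑2‑en‑3‑yl]‑4‑methylpent‑3‑enyl N,N‑diisopropylcarbamate | COC1(c2cc(OC)ccc2OC)C(=O)C=C1[C@@H](CC=C(C)C)OC(=O)N(C(C)C)C(C)C
A3 | alternative 2 | 8‑hydroxy‑5‑methoxy‑6‑[(1R)‑1‑(tert‑butyldimethylsilyloxy)‑4‑methylpent‑3‑enyl]naphthalene‑1,4‑dione | COc1c([C@@H](CC=C(C)C)O[Si](C)(C)C(C)(C)C)cc(O)c2c1C(=O)C=CC2=O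
A4 | alternative 2 | 6‑hydroxy‑3‑methoxy‑4‑[(1R)‑1‑(tert‑butyldimethylsilyloxy)‑4‑methylpent‑3‑enyl]‑2H‑pyran‑2‑one | COC1=C([C@@H](CC=C(C)C)O[Si](C)(C)C(C)(C)C)C=C(O)OC1=O
A5 | alternative 2 | 1,4‑benzoquinone | O=C1C=CC(=O)C=C1
A6 | alternative 3 | 2‑[(1R)‑1‑(tert‑butyldimethylsilyloxy)‑4‑methylpent‑3‑enyl]‑5,8‑dimethoxy‑4‑[2‑(trimethylsilyl)ethoxy]naphthalen‑1‑ol | Oc1c([C@@H](CC=C(C)C)O[Si](C)(C)C(C)(C)C)cc(OCC[Si](C)(C)C)c2c(OC)ccc(OC)c12
A7 | alternative 3 | pentacarbonyl{(2,5‑dimethoxyphenyl)[2‑(trimethylsilyl)ethoxy]methylidene}chromium | COc1ccc(OC)c(c1)C(OCC[Si](C)(C)C)=[Cr](=C=O)(=C=O)(=C=O)(=C=O)=C=O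
A8 | alternative 3 | tert‑butyldimethyl{[(3R)‑6‑methylhept‑5‑en‑1‑yn‑3‑yl]oxy}silane | C#C[C@@H](CC=C(C)C)O[Si](C)(C)C(C)(C)C
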